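**Retrosynthetic overview**

1. Last, periodate cleaves two cis-cyclopentanediol masks to release all four aldehydes; before that, two ester bonds join core diol 25 to two equivalents of acetonide acid 32 (from enone 26: enolate alkylation sets the S centre of each acyl unit, the ethylidene becomes the E-enal).
2. In the core cyclopentane (C-1 OAcyl, C-2 CH3, C-3 CH2OH, C-4 side chain, C-5 H2) the unsubstituted C-5 beside oxygenated C-1, flanked by C-4 and methyl-bearing C-2, is read as a two-carbon enone unit inserted into a homoallylic radical: C-4–C-5 by intermolecular addition, C-1–C-2 by 5-exo closure onto a vinyl group whose terminus becomes the C-2 methyl (radical [3+2] annulation with methyl vinyl ketone).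
3. The acetyl group brought in by the enone is a bond absent from the target: it lets C-1 be set by equilibration and is then excised by Baeyer–Villiger oxidation; the aldol hydroxyl used as radical leaving group is likewise traceless.
4. The radical precursor comes from two Evans crotonimide reactions: dienolate alkylation fixes the CH(CH2OBn)(CH2OTBS) carbon with its two arms already told apart, and dienolate aldol fixes the vinyl-bearing carbon.
5. Ring order: the two acetonide-bearing cyclopentanes of the acyl units exist from the start (26) and are opened last; the only ring of the target, the core cyclopentane, is formed in step 11.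

Key step: step 11

Assumption: the two carbinol carbons of each acetonide-masked cyclopentane become aldehydes in step 21, so their configuration is inconsequential; non-isolated diol 10 forms as a mixture at its new carbinol centre.

**Step 1**
Reactants: 1 (S)-4-benzyl-1,3-oxazolidin-2-one; 2 (E)-but-2-enoyl chloride
Product: 4 (S)-4-benzyl-3-[(E)-but-2-enoyl]-1,3-oxazolidin-2-one, via lithium oxazolidinide 3 (not isolated)
Conditions: n-BuLi, THF, −78 °C; then 2, −78 to 0 °C
Reagents that add atoms: none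
Why: N-acylation of the lithiated oxazolidinone by the acid chloride (standard Evans imide formation); no stereocentre is formed.

**Step 2**
Reactants: 4 (S)-4-benzyl-3-[(E)-but-2-enoyl]-1,3-oxazolidin-2-one; 5 benzyl chloromethyl ether
Product: 7 (4S)-4-benzyl-3-[(2R)-2-[(benzyloxy)methyl]but-3-enoyl]-1,3-oxazolidin-2-one, via sodium dienolate 6 (not isolated)
Conditions: NaHMDS, THF, −78 °C; then 5, −78 to −40 °C
Reagents that add atoms: none
Why: Evans deconjugative alkylation: γ-deprotonation gives the chelated (Z)-dienolate, which should be alkylated at the α-carbon on the face opposite the benzyl group, setting the (2R) centre that becomes the CH(CH2O)2 carbon with its two arms already differentiated.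

**Step 3**
Reactants: 7 (4S)-4-benzyl-3-[(2R)-2-[(benzyloxy)methyl]but-3-enoyl]-1,3-oxazolidin-2-one
Product: 8 (2S)-2-[(benzyloxy)methyl]but-3-en-1-ol
Conditions: LiBH4, H2O (1 equiv), Et2O, 0 °C
Reagents that add atoms: none
Why: Reductive cleavage of the N-acyl oxazolidinone by LiBH4 should give the primary alcohol and return the auxiliary without touching the stereocentre or the vinyl group.

**Step 4**
Reactants: 8 (2S)-2-[(benzyloxy)methyl]but-3-en-1-ol
Product: 9 tert-butyl{[(2R)-2-[(benzyloxy)methyl]but-3-en-1-yl]oxy}dimethylsilane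
Conditions: TBSCl, imidazole, DMF, 0 °C to rt
Reagents that add atoms: tert-butyldimethylsilyl chloride, CC(C)(C)[Si](C)(C)Cl
Why: Standard silylation of a primary alcohol; this arm stays protected until the end and becomes the free CH2OH of the side chain.

**Step 5**
Reactants: 9 tert-butyl{[(2R)-2-[(benzyloxy)methyl]but-3-en-1-yl]oxy}dimethylsilane
Product: 11 (2R)-3-(benzyloxy)-2-{[(tert-butyldimethylsilyl)oxy]methyl}propanal, via vicinal diol 10 (not isolated)
Conditions: OsO4 (2 mol %), NaIO4, 2,6-lutidine, dioxane/H2O (3:1), rt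
Reagents that add atoms: osmium tetroxide, O=[Os](=O)(=O)=O
Why: Lemieux–Johnson oxidative cleavage (catalytic dihydroxylation, then periodate glycol cleavage) should turn the vinyl group into the aldehyde under buffered conditions that spare the α-stereocentre; the aldehyde is used at once.

**Step 6**
Reactants: 12 (R)-4-benzyl-1,3-oxazolidin-2-one; 2 (E)-but-2-enoyl chloride
Product: 14 (R)-4-benzyl-3-[(E)-but-2-enoyl]-1,3-oxazolidin-2-one, via lithium oxazolidinide 13 (not isolated)
Conditions: n-BuLi, THF, −78 °C; then 2, −78 to 0 °C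
Reagents that add atoms: none
Why: Same N-acylation as in step 1, in the enantiomeric auxiliary series.

**Step 7**
Reactants: 14 (R)-4-benzyl-3-[(E)-but-2-enoyl]-1,3-oxazolidin-2-one; 11 (2R)-3-(benzyloxy)-2-{[(tert-butyldimethylsilyl)oxy]methyl}propanal
Product: 16 (4R)-4-benzyl-3-[(2R,3S,4R)-4-[(benzyloxy)methyl]-5-[(tert-butyldimethylsilyl)oxy]-2-ethenyl-3-hydroxypentanoyl]-1,3-oxazolidin-2-one, via boron dienolate 15 (not isolated)
Conditions: Bu2BOTf, Et3N, CH2Cl2, −78 to 0 °C; then 11, −78 to 0 °C; H2O2, pH 7 buffer, MeOH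
Reagents that add atoms: none
Why: Evans syn-aldol reaction of the dibutylboron (Z)-dienolate at its α-carbon through a Zimmerman–Traxler transition state; the auxiliary should set the vinyl-bearing centre (2R), while the carbinol centre (3S) only serves as the later radical site.

**Step 8**
Reactants: 16 aldol adduct
Product: 17 (2S,3R,4R)-4-[(benzyloxy)methyl]-5-[(tert-butyldimethylsilyl)oxy]-2-ethenylpentane-1,3-diol
Conditions: LiBH4, MeOH (1 equiv), THF, 0 °C
Reagents that add atoms: none
Why: Reductive removal of the auxiliary takes the acyl carbon to the CH2OH level, so no carbonyl remains next to the vinyl-bearing carbon in the radical step.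

**Step 9**
Reactants: 17 (2S,3R,4R)-4-[(benzyloxy)methyl]-5-[(tert-butyldimethylsilyl)oxy]-2-ethenylpentane-1,3-diol
Product: 18 (2R,3R,4S)-2-[(benzyloxy)methyl]-1-[(tert-butyldimethylsilyl)oxy]-4-{[(tert-butyldimethylsilyl)oxy]methyl}hex-5-en-3-ol
Conditions: TBSCl (1.05 equiv), imidazole, CH2Cl2, 0 °C
Reagents that add atoms: tert-butyldimethylsilyl chloride, CC(C)(C)[Si](C)(C)Cl
Why: Selective silylation of the primary hydroxyl over the hindered secondary one; the bulky CH2OTBS group is also the steric control element of step 11.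

**Step 10**
Reactants: 18 (2R,3R,4S)-2-[(benzyloxy)methyl]-1-[(tert-butyldimethylsilyl)oxy]-4-{[(tert-butyldimethylsilyl)oxy]methyl}hex-5-en-3-ol
Product: 19 O-[(2R,3R,4S)-2-[(benzyloxy)methyl]-1-[(tert-butyldimethylsilyl)oxy]-4-{[(tert-butyldimethylsilyl)oxy]methyl}hex-5-en-3-yl] O-phenyl carbonothioate
Conditions: PhOC(S)Cl, pyridine, DMAP (cat.), CH2Cl2, 0 °C to rt
Reagents that add atoms: O-phenyl chlorothionoformate, S=C(Cl)Oc1ccccc1
Why: Thioacylation of the secondary alcohol gives a Barton–McCombie radical precursor under non-basic conditions.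

**Step 11**
Reactants: 19 O-phenyl thionocarbonate; 20 but-3-en-2-one
Product: 22 1-[(1R,2R,3R,4R)-4-[(2R)-1-(benzyloxy)-3-[(tert-butyldimethylsilyl)oxy]propan-2-yl]-3-{[(tert-butyldimethylsilyl)oxy]methyl}-2-methylcyclopentyl]ethan-1-one, via acetyl epimer 21 (not isolated)
Conditions: (Me3Si)3SiH (syringe pump), Et3B/air, 20 (20 equiv, 2 M), PhH, rt; concentrate; then DBU (cat.), CH2Cl2, rt
Reagents that add atoms: none
Why: The silyl radical adds to C=S and the adduct fragments to the secondary radical at the former carbinol carbon, which adds to the CH2 terminus of the enone (first new bond, CH–CH2); the resulting α-keto radical closes onto the neighbouring vinyl group (second new bond, C(acetyl)–CH(CH3)) and the primary radical takes hydrogen from the silane to become the ring methyl. The closest known reaction type is the radical [3+2] annulation of but-3-enyl radicals with electron-poor alkenes (Giese addition followed by 5-hexenyl cyclisation), here fed by a Barton–McCombie fragmentation. The single ring closes in the 5-exo-trig mode. The carbon that loses oxygen should be set by addition anti to the CH2OTBS group of the adjacent vinyl-bearing centre (Felkin-type conformer, its C–H eclipsing the bulky dioxygenated branch); the methyl-bearing carbon by the chair-like Beckwith–Houk transition state with both ring substituents pseudo-equatorial (methyl cis to the chain, trans to CH2OTBS); the acetyl-bearing carbon thermodynamically by the DBU equilibration (acetyl trans to the vicinal methyl). The step needs trapping by the enone to outrun hydrogen transfer, 1,5-hydrogen shift from the benzyl ether and the 1,2-vinyl shift of the homoallylic radical; the high enone concentration, room temperature and slow silane feed should secure this, and with no carbonyl next to the vinyl-bearing carbon the shift has no driving force.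

**Step 12**
Reactants: 22 all-trans methyl ketone
Product: 23 (1R,2R,3S,4R)-4-[(2R)-1-(benzyloxy)-3-[(tert-butyldimethylsilyl)oxy]propan-2-yl]-3-{[(tert-butyldimethylsilyl)oxy]methyl}-2-methylcyclopentyl acetate
Conditions: CF3CO3H (from (CF3CO)2O and urea·H2O2), Na2HPO4, CH2Cl2, 0 °C
Reagents that add atoms: trifluoroperoxyacetic acid, OOC(=O)C(F)(F)F
Why: Baeyer–Villiger oxidation; the secondary ring carbon migrates in preference to methyl with retention, so the equilibrated C–acetyl bond becomes the C–O bond with oxygen trans to the methyl group.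

**Step 13**
Reactants: 23 acetate
Product: 24 (1R,2R,3S,4R)-4-[(2R)-1-(benzyloxy)-3-[(tert-butyldimethylsilyl)oxy]propan-2-yl]-3-{[(tert-butyldimethylsilyl)oxy]methyl}-2-methylcyclopentan-1-ol
Conditions: K2CO3, MeOH, rt
Reagents that add atoms: none
Why: Base-catalysed methanolysis of the acetate; silyl and benzyl ethers should be stable.

**Step 14**
Reactants: 24 benzyl ether alcohol
Product: 25 (1R,2R,3S,4R)-4-[(2R)-1-[(tert-butyldimethylsilyl)oxy]-3-hydroxypropan-2-yl]-3-{[(tert-butyldimethylsilyl)oxy]methyl}-2-methylcyclopentan-1-ol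
Conditions: H2 (1 atm), 10% Pd/C, EtOAc, rt
Reagents that add atoms: none
Why: Hydrogenolysis of the benzyl ether (no alkene is present at this stage) frees exactly the two hydroxyls that carry acyl groups in the target.

**Step 15**
Reactants: 26 (3aR,6aR)-2,2-dimethyl-3a,6a-dihydro-4H-cyclopenta[d][1,3]dioxol-4-one
Product: 27 (3aR,6aR)-2,2-dimethyltetrahydro-4H-cyclopenta[d][1,3]dioxol-4-one
Conditions: H2 (1 atm), 10% Pd/C, EtOAc, rt
Reagents that add atoms: none
Why: Catalytic hydrogenation of the enone C=C bond.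

**Step 16**
Reactants: 27 saturated ketone; 28 methyl bromoacetate
Product: 30 methyl 2-[(3aR,5S,6aR)-2,2-dimethyl-4-oxotetrahydro-4H-cyclopenta[d][1,3]dioxol-5-yl]acetate, via lithium enolate 29 (not isolated)
Conditions: LDA, THF, −78 °C; then 28, DMPU, −78 to −40 °C
Reagents that add atoms: none
Why: Kinetic enolate formation away from the alkoxy-bearing α-carbon and alkylation on the convex face, trans to the dioxolane oxygens, should set the centre that becomes the (3S) carbon of each acyl unit.

**Step 17**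
Reactants: 30 keto ester
Product: 31 methyl 2-[(3aS,4E,5S,6aR)-4-ethylidene-2,2-dimethyltetrahydro-4H-cyclopenta[d][1,3]dioxol-5-yl]acetate
Conditions: EtPPh3Br, KOtBu, THF, 0 °C; then 30, 0 °C to rt
Reagents that add atoms: ethyltriphenylphosphonium bromide, CC[P+](c1ccccc1)(c1ccccc1)c1ccccc1.[Br-]
Why: Wittig olefination with a non-stabilised ylide under kinetic control should place the methyl group cis to the more encumbered α-carbon (the CH(CH2CO2Me) carbon), giving the E-ethylidene that later becomes the E-enal; the minor isomer would be removed by chromatography.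

**Step 18**
Reactants: 31 ethylidene ester
Product: 32 2-[(3aS,4E,5S,6aR)-4-ethylidene-2,2-dimethyltetrahydro-4H-cyclopenta[d][1,3]dioxol-5-yl]acetic acid
Conditions: LiOH, THF/H2O, 0 °C to rt; then 1 M HCl to pH 3
Reagents that add atoms: lithium hydroxide, [Li+].[OH-]
Why: Saponification of the methyl ester; the non-conjugated exocyclic alkene and the acetonide should be unaffected.

**Step 19**
Reactants: 25 core diol; 32 acetonide acid (2.5 equiv)
Product: 33 bis-ester of diol 25 (primary and ring hydroxyl) with acid 32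
Conditions: EDC·HCl, DMAP, CH2Cl2, 0 °C to rt
Reagents that add atoms: none
Why: Steglich esterification of both free hydroxyls with retention at the ring carbinol; the two other hydroxymethyl groups are silyl-protected.

**Step 20**
Reactants: 33 bis-ester
Product: 34 hexaol (both silyl ethers and both acetonides removed)
Conditions: 1 M HCl/THF (1:3), 0 °C to rt
Reagents that add atoms: none
Why: Mild acid hydrolysis of the primary TBS ethers and the two acetonides; base and heat are avoided so that 1,3-acyl shift between the two side-chain arms should not scramble the side-chain stereocentre.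

**Step 21**
Reactants: 34 hexaol
Product: 35 CNP0192766.1
Conditions: NaIO4, THF/H2O (pH 7 phosphate), 0 °C
Reagents that add atoms: none
Why: Malaprade glycol cleavage of the two cis-cyclopentanediols gives both 1,5-dialdehyde units with the E-enal geometry and the (3S) centres in place; the two free core hydroxyls are 1,5-related and should not be cleaved.

**Compound list**

1 | (S)-4-benzyl-1,3-oxazolidin-2-one | O=C1N[C@@H](Cc2ccccc2)CO1 | starting material
2 | (E)-but-2-enoyl chloride | C/C=C/C(Cl)=O | starting material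
3 | lithium (S)-4-benzyl-2-oxo-1,3-oxazolidin-3-ide | [Li+].O=C1[N-][C@@H](Cc2ccccc2)CO1 | intermediate
4 | (S)-4-benzyl-3-[(E)-but-2-enoyl]-1,3-oxazolidin-2-one | C/C=C/C(=O)N1[C@@H](Cc2ccccc2)COC1=O | intermediate
5 | benzyl chloromethyl ether | ClCOCc1ccccc1 | starting material
6 | sodium (Z)-dienolate of 4 | [Na+].C=C/C=C(\[O-])N1[C@@H](Cc2ccccc2)COC1=O | intermediate
7 | (4S)-4-benzyl-3-[(2R)-2-[(benzyloxy)methyl]but-3-enoyl]-1,3-oxazolidin-2-one | c1ccccc1COC[C@@H](C=C)C(=O)N1[C@@H](Cc2ccccc2)COC1=O | intermediate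
8 | (2S)-2-[(benzyloxy)methyl]but-3-en-1-ol | c1ccccc1COC[C@H](CO)C=C | intermediate
9 | tert-butyl{[(2R)-2-[(benzyloxy)methyl]but-3-en-1-yl]oxy}dimethylsilane | c1ccccc1COC[C@H](CO[Si](C)(C)C(C)(C)C)C=C | intermediate
10 | (3R)-3-[(benzyloxy)methyl]-4-[(tert-butyldimethylsilyl)oxy]butane-1,2-diol (both C-2 epimers) | c1ccccc1COC[C@H](CO[Si](C)(C)C(C)(C)C)C(O)CO | intermediate
11 | (2R)-3-(benzyloxy)-2-{[(tert-butyldimethylsilyl)oxy]methyl}propanal | c1ccccc1COC[C@H](CO[Si](C)(C)C(C)(C)C)C=O | intermediate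
12 | (R)-4-benzyl-1,3-oxazolidin-2-one | O=C1N[C@H](Cc2ccccc2)CO1 | starting material
13 | lithium (R)-4-benzyl-2-oxo-1,3-oxazolidin-3-ide | [Li+].O=C1[N-][C@H](Cc2ccccc2)CO1 | intermediate
14 | (R)-4-benzyl-3-[(E)-but-2-enoyl]-1,3-oxazolidin-2-one | C/C=C/C(=O)N1[C@H](Cc2ccccc2)COC1=O | intermediate
15 | dibutylboron (Z)-dienolate of 14 | C=C/C=C(\OB(CCCC)CCCC)N1[C@H](Cc2ccccc2)COC1=O | intermediate
16 | (4R)-4-benzyl-3-[(2R,3S,4R)-4-[(benzyloxy)methyl]-5-[(tert-butyldimethylsilyl)oxy]-2-ethenyl-3-hydroxypentanoyl]-1,3-oxazolidin-2-one | c1ccccc1COC[C@H](CO[Si](C)(C)C(C)(C)C)[C@H](O)[C@@H](C=C)C(=O)N1[C@H](Cc2ccccc2)COC1=O | intermediate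
17 | (2S,3R,4R)-4-[(benzyloxy)methyl]-5-[(tert-butyldimethylsilyl)oxy]-2-ethenylpentane-1,3-diol | c1ccccc1COC[C@H](CO[Si](C)(C)C(C)(C)C)[C@H](O)[C@@H](C=C)CO | intermediate
18 | (2R,3R,4S)-2-[(benzyloxy)methyl]-1-[(tert-butyldimethylsilyl)oxy]-4-{[(tert-butyldimethylsilyl)oxy]methyl}hex-5-en-3-ol | c1ccccc1COC[C@H](CO[Si](C)(C)C(C)(C)C)[C@H](O)[C@@H](C=C)CO[Si](C)(C)C(C)(C)C | intermediate
19 | O-[(2R,3R,4S)-2-[(benzyloxy)methyl]-1-[(tert-butyldimethylsilyl)oxy]-4-{[(tert-butyldimethylsilyl)oxy]methyl}hex-5-en-3-yl] O-phenyl carbonothioate | c1ccccc1COC[C@H](CO[Si](C)(C)C(C)(C)C)[C@H](OC(=S)Oc1ccccc1)[C@@H](C=C)CO[Si](C)(C)C(C)(C)C | intermediate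
20 | but-3-en-2-one (methyl vinyl ketone) | CC(=O)C=C | starting material
21 | 1-[(1S,2R,3R,4R)-4-[(2R)-1-(benzyloxy)-3-[(tert-butyldimethylsilyl)oxy]propan-2-yl]-3-{[(tert-butyldimethylsilyl)oxy]methyl}-2-methylcyclopentyl]ethan-1-one (acetyl cis to methyl) | c1ccccc1COC[C@H](CO[Si](C)(C)C(C)(C)C)[C@@H]1C[C@H](C(C)=O)[C@H](C)[C@H]1CO[Si](C)(C)C(C)(C)C | intermediate
22 | 1-[(1R,2R,3R,4R)-4-[(2R)-1-(benzyloxy)-3-[(tert-butyldimethylsilyl)oxy]propan-2-yl]-3-{[(tert-butyldimethylsilyl)oxy]methyl}-2-methylcyclopentyl]ethan-1-one (all-trans) | c1ccccc1COC[C@H](CO[Si](C)(C)C(C)(C)C)[C@@H]1C[C@@H](C(C)=O)[C@H](C)[C@H]1CO[Si](C)(C)C(C)(C)C | intermediate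
23 | (1R,2R,3S,4R)-4-[(2R)-1-(benzyloxy)-3-[(tert-butyldimethylsilyl)oxy]propan-2-yl]-3-{[(tert-butyldimethylsilyl)oxy]methyl}-2-methylcyclopentyl acetate | c1ccccc1COC[C@H](CO[Si](C)(C)C(C)(C)C)[C@@H]1C[C@@H](OC(C)=O)[C@H](C)[C@H]1CO[Si](C)(C)C(C)(C)C | intermediate
24 | (1R,2R,3S,4R)-4-[(2R)-1-(benzyloxy)-3-[(tert-butyldimethylsilyl)oxy]propan-2-yl]-3-{[(tert-butyldimethylsilyl)oxy]methyl}-2-methylcyclopentan-1-ol | c1ccccc1COC[C@H](CO[Si](C)(C)C(C)(C)C)[C@@H]1C[C@@H](O)[C@H](C)[C@H]1CO[Si](C)(C)C(C)(C)C | intermediate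
25 | (1R,2R,3S,4R)-4-[(2R)-1-[(tert-butyldimethylsilyl)oxy]-3-hydroxypropan-2-yl]-3-{[(tert-butyldimethylsilyl)oxy]methyl}-2-methylcyclopentan-1-ol | OC[C@H](CO[Si](C)(C)C(C)(C)C)[C@@H]1C[C@@H](O)[C@H](C)[C@H]1CO[Si](C)(C)C(C)(C)C | intermediate
26 | (3aR,6aR)-2,2-dimethyl-3a,6a-dihydro-4H-cyclopenta[d][1,3]dioxol-4-one | O=C1C=C[C@H]2OC(C)(C)O[C@@H]12 | starting material
27 | (3aR,6aR)-2,2-dimethyltetrahydro-4H-cyclopenta[d][1,3]dioxol-4-one | O=C1CC[C@H]2OC(C)(C)O[C@@H]12 | intermediate
28 | methyl bromoacetate | COC(=O)CBr | starting material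
29 | lithium enolate of 27 (enolised toward the CH2 group) | [Li+].[O-]C1=CC[C@H]2OC(C)(C)O[C@@H]12 | intermediate
30 | methyl 2-[(3aR,5S,6aR)-2,2-dimethyl-4-oxotetrahydro-4H-cyclopenta[d][1,3]dioxol-5-yl]acetate | COC(=O)C[C@@H]1C[C@H]2OC(C)(C)O[C@H]2C1=O | intermediate
31 | methyl 2-[(3aS,4E,5S,6aR)-4-ethylidene-2,2-dimethyltetrahydro-4H-cyclopenta[d][1,3]dioxol-5-yl]acetate | COC(=O)C[C@@H]1C[C@H]2OC(C)(C)O[C@H]2/C1=C/C | intermediate
32 | 2-[(3aS,4E,5S,6aR)-4-ethylidene-2,2-dimethyltetrahydro-4H-cyclopenta[d][1,3]dioxol-5-yl]acetic acid | OC(=O)C[C@@H]1C[C@H]2OC(C)(C)O[C@H]2/C1=C/C | intermediate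
33 | bis-ester: diol 25 acylated at the primary and at the ring hydroxyl by acid 32 (two TBS ethers and two acetonides retained) | O=C(C[C@@H]1C[C@H]2OC(C)(C)O[C@H]2/C1=C/C)OC[C@H](CO[Si](C)(C)C(C)(C)C)[C@@H]1C[C@@H](OC(=O)C[C@@H]2C[C@H]3OC(C)(C)O[C@H]3/C2=C/C)[C@H](C)[C@H]1CO[Si](C)(C)C(C)(C)C | intermediate
34 | hexaol: [(2S)-3-hydroxy-2-[(1R,2S,3R,4R)-2-(hydroxymethyl)-3-methyl-4-(acyloxy)cyclopentyl]propyl] ester, both acyl groups being 2-[(1S,2E,3S,4R)-2-ethylidene-3,4-dihydroxycyclopentyl]acetyl | O=C(C[C@@H]1C[C@@H](O)[C@@H](O)/C1=C/C)OC[C@H](CO)[C@@H]1C[C@@H](OC(=O)C[C@@H]2C[C@@H](O)[C@@H](O)/C2=C/C)[C@H](C)[C@H]1CO | intermediate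
35 | CNP0192766.1: (2S)-3-hydroxy-2-[(1R,2S,3R,4R)-4-{[(3S,4E)-4-formyl-3-(2-oxoethyl)hex-4-enoyl]oxy}-2-(hydroxymethyl)-3-methylcyclopentyl]propyl (3S,4E)-4-formyl-3-(2-oxoethyl)hex-4-enoate | C/C=C(/C=O)[C@@H](CC=O)CC(=O)OC[C@H](CO)[C@@H]1C[C@@H](OC(=O)C[C@H](CC=O)/C(C=O)=C\C)[C@H](C)[C@H]1CO | target

**Step count and risks**

Total step count: 21. Longest linear sequence: 16 steps (1–5, 7–14, 19–21); step 6 and steps 15–18 are side branches.

Steps most likely to fail:

1. Step 11 (radical annulation). The chain may be lost to hydrogen transfer before addition or ring closure, to telomerisation of the enone, or to 1,2-vinyl migration of the homoallylic radical; addition may also occur on the wrong face of the radical. Fallback: the two bonds would be made in separate known operations. From 19, Giese addition to vinylboronic acid pinacol ester (Bu3SnH at high concentration, AIBN, PhH, 80 °C, so that the α-boryl radical is reduced before it can cyclise) should give the open-chain pinacol boronate F1. NaBO3 oxidation gives the primary alcohol F2 and Dess–Martin oxidation the aldehyde F3. SmI2/HMPA/t-BuOH ketyl–olefin cyclisation (5-exo, hydroxyl anti to the new methyl group) then rejoins the route at alcohol 24.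

2. Step 17 (ethylidenation). Alkene geometry may be poorly controlled, and the basic ylide may cause β-elimination of the dioxolane oxygen. Fallback: a stereodivergent Peterson olefination. From 30, CeCl3-mediated addition of 1-(trimethylsilyl)ethyllithium (THF, −78 °C) should give the two separable β-hydroxysilanes F4 and F5. F4 is eliminated syn with KH (THF, 0 °C) and F5 anti with AcOH/NaOAc; both should converge on the E-alkene and rejoin the route at 31.

3. Step 2 (deconjugative alkylation). Alkylation may occur at the γ-carbon, and the β,γ-unsaturated imide may slip back into conjugation. Fallback: the stereocentre is made by hydroxymethylation instead. From 1, acylation with 3-(benzyloxy)propanoyl chloride (n-BuLi, THF) gives (S)-4-benzyl-3-[3-(benzyloxy)propanoyl]-1,3-oxazolidin-2-one F6. Evans hydroxymethylation (TiCl4, i-Pr2NEt, then s-trioxane/TiCl4, CH2Cl2, 0 °C) gives the (2S)-hydroxymethyl imide F7. TBSCl/imidazole gives the silyl ether F8, LiBH4 the alcohol F9, and Dess–Martin oxidation rejoins the route at aldehyde 11.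

**Further compounds**

F1 | step 11 | 2-{2-[(3R,4R)-3-[(2R)-1-(benzyloxy)-3-[(tert-butyldimethylsilyl)oxy]propan-2-yl]-4-{[(tert-butyldimethylsilyl)oxy]methyl}hex-5-en-1-yl]}-4,4,5,5-tetramethyl-1,3,2-dioxaborolane | c1ccccc1COC[C@H](CO[Si](C)(C)C(C)(C)C)[C@H](CCB1OC(C)(C)C(C)(C)O1)[C@@H](C=C)CO[Si](C)(C)C(C)(C)C
F2 | step 11 | (3R,4R)-3-[(2R)-1-(benzyloxy)-3-[(tert-butyldimethylsilyl)oxy]propan-2-yl]-4-{[(tert-butyldimethylsilyl)oxy]methyl}hex-5-en-1-ol | c1ccccc1COC[C@H](CO[Si](C)(C)C(C)(C)C)[C@H](CCO)[C@@H](C=C)CO[Si](C)(C)C(C)(C)C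
F3 | step 11 | (3R,4R)-3-[(2R)-1-(benzyloxy)-3-[(tert-butyldimethylsilyl)oxy]propan-2-yl]-4-{[(tert-butyldimethylsilyl)oxy]methyl}hex-5-enal | c1ccccc1COC[C@H](CO[Si](C)(C)C(C)(C)C)[C@H](CC=O)[C@@H](C=C)CO[Si](C)(C)C(C)(C)C
F4 | step 17 | β-hydroxysilane from 30: tertiary hydroxyl cis to the dioxolane oxygens, 1-(trimethylsilyl)ethyl group on the ketone carbon, silyl-bearing carbon as in the SMILES (syn-elimination gives E) | COC(=O)C[C@@H]1C[C@H]2OC(C)(C)O[C@H]2[C@]1(O)[C@H](C)[Si](C)(C)C
F5 | step 17 | epimer of F4 at the silyl-bearing carbon (anti-elimination gives E) | COC(=O)C[C@@H]1C[C@H]2OC(C)(C)O[C@H]2[C@]1(O)[C@@H](C)[Si](C)(C)C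
F6 | step 2 | (S)-4-benzyl-3-[3-(benzyloxy)propanoyl]-1,3-oxazolidin-2-one | O=C(CCOCc1ccccc1)N1[C@@H](Cc2ccccc2)COC1=O
F7 | step 2 | (4S)-4-benzyl-3-[(2S)-3-(benzyloxy)-2-(hydroxymethyl)propanoyl]-1,3-oxazolidin-2-one | c1ccccc1COC[C@H](CO)C(=O)N1[C@@H](Cc2ccccc2)COC1=O
F8 | step 2 | (4S)-4-benzyl-3-[(2R)-3-(benzyloxy)-2-{[(tert-butyldimethylsilyl)oxy]methyl}propanoyl]-1,3-oxazolidin-2-one | c1ccccc1COC[C@H](CO[Si](C)(C)C(C)(C)C)C(=O)N1[C@@H](Cc2ccccc2)COC1=O
F9 | step 2 | (2R)-3-(benzyloxy)-2-{[(tert-butyldimethylsilyl)oxy]methyl}propan-1-ol | c1ccccc1COC[C@H](CO[Si](C)(C)C(C)(C)C)CO
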